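**Assumption:** the target SMILES carries no stereocentre and the 2-aryl axis is not configurationally stable, so the molecule is achiral and there is no enantiomer to select.

**Retrosynthetic overview**
1. Target ⇒ its 3',6'-di-O-benzyl ether (final hydrogenolysis). Rings A and B are bought as benzene rings; ring C is the only ring built, and it is built last.
2. Ring C ⇒ O1–C2 bond by acid cyclodehydration of a 1,3-diketone. Ring A of the diketone is symmetric, so either ortho-hydroxyl gives the same flavone.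
3. Diketone ⇒ C-acylation of the lithium polyanion of 2,4,6-trihydroxy-3,5-dimethoxyacetophenone with 3,6-bis(benzyloxy)-2-methoxybenzoyl chloride.
4. Ring A ketone ⇒ both C–OMe bonds made in one operation on 2,4,6-trihydroxyacetophenone by a new diazo-transfer / aromatising double carbenoid O–H insertion into methanol.
5. Ring B acid ⇒ ortho-lithiation/carboxylation of methoxyhydroquinone dibenzyl ether.

**Route**

Step 1
Reactants: 1 2-methoxybenzene-1,4-diol (methoxyhydroquinone)
Product: 2 1,4-bis(benzyloxy)-2-methoxybenzene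
Conditions: BnBr (2.3 equiv), K2CO3, DMF, 60 °C, N2
Reagents that add atoms: benzyl bromide, BrCc1ccccc1
Why: Williamson ether synthesis (SN2 of both phenoxides on benzyl bromide), run under nitrogen because the hydroquinone dianion is air-sensitive.

Step 2
Reactants: 2 1,4-bis(benzyloxy)-2-methoxybenzene
Product: 4 3,6-bis(benzyloxy)-2-methoxybenzoic acid, via aryllithium 3 (not isolated)
Conditions: n-BuLi (1.15 equiv), THF, 0 °C, 1 h; CO2, –78 °C to rt; aq. HCl
Reagents that add atoms: carbon dioxide, O=C=O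
Why: Directed ortho-metalation: the C3–H flanked by OMe and OBn is the most acidic and doubly coordinated site, as in the lithiation of 1,2,4-trimethoxybenzene, and the aryllithium is trapped by carboxylation.

Step 3
Reactants: 5 1-(2,4,6-trihydroxyphenyl)ethan-1-one (2,4,6-trihydroxyacetophenone, dried)
Product: 7 1-(2,4,6-trihydroxy-3,5-dimethoxyphenyl)ethan-1-one, via bis(diazo) triketone 6 (not isolated)
Conditions: p-ABSA (2.2 equiv), Et3N, MeCN, 0 °C; silica plug, no concentration; then Rh2(OAc)4 (2 mol%), MeOH/ClCH2CH2Cl, 60 °C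
Reagents that add atoms: methanol, CO
Why: Proposed new method: formal double C–H methoxylation of an acylphloroglucinol by diazo transfer and aromatising carbenoid O–H insertion; 5 reacts through its triketone tautomers, so each ring CH (C3 and C5) is a 1,3-dicarbonyl carbon that accepts a diazo group from the sulfonyl azide to give 6, and Rh2(OAc)4 (divalent rhodium) then expels N2 from each diazo carbon to give an electrophilic carbenoid flanked by two carbonyls, which methanol attacks at oxygen (oxonium ylide, 1,2-proton shift) to leave a C(H)(OMe) unit whose enolisation restores the benzene ring; the oxidising reagent is consumed before the electron-rich product exists, which avoids the over-oxidation that defeats direct oxidative methoxylation of polyphenols; the closest known reaction types are Regitz diazo transfer to cyclic 1,3-diketones and activated phenols and dirhodium-catalysed O–H insertion of 2-diazo-1,3-diketones into alcohols.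

Step 4
Reactants: 4 3,6-bis(benzyloxy)-2-methoxybenzoic acid; 7 1-(2,4,6-trihydroxy-3,5-dimethoxyphenyl)ethan-1-one
Product: 10 2-[3,6-bis(benzyloxy)-2-methoxyphenyl]-5,7-dihydroxy-6,8-dimethoxy-4H-chromen-4-one, via acid chloride 8 (not isolated), via diketone 9 (not isolated)
Conditions: 4, (COCl)2, cat. DMF, CH2Cl2, rt, evaporate; 7, LiN(SiMe3)2 (5.2 equiv), THF, –78 °C, then 8, –78 °C to rt; aq. HCl; crude in AcOH, 0.5% H2SO4, 80 °C
Reagents that add atoms: none
Why: Claisen-type C-acylation of the acetophenone polyanion (three phenoxides plus the enolate, which is the most nucleophilic site) by the aroyl chloride, then acid-catalysed cyclodehydration that forms the O1–C2 bond of ring C; ring A is symmetric and ring B has no free ortho-hydroxyl, so only one flavone can form.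

Step 5
Reactants: 10 2-[3,6-bis(benzyloxy)-2-methoxyphenyl]-5,7-dihydroxy-6,8-dimethoxy-4H-chromen-4-one
Product: 11 5,7-dihydroxy-2-(3,6-dihydroxy-2-methoxyphenyl)-6,8-dimethoxy-4H-chromen-4-one (5,7,3',6'-tetrahydroxy-6,8,2'-trimethoxyflavone)
Conditions: H2 (1 atm), 10% Pd/C, EtOAc/MeOH, rt; filter and concentrate under argon
Reagents that add atoms: none
Why: Hydrogenolysis of the two benzyl aryl ethers; the C2=C3 bond is a hindered vinylogous ester that is not reduced at 1 atm, and the methyl ethers are untouched.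

**Compound list**
1 | 2-methoxybenzene-1,4-diol (methoxyhydroquinone) | COc1cc(O)ccc1O | starting material
2 | 1,4-bis(benzyloxy)-2-methoxybenzene | COc1cc(OCc2ccccc2)ccc1OCc1ccccc1 | intermediate
3 | [3,6-bis(benzyloxy)-2-methoxyphenyl]lithium | [Li]c1c(OC)c(OCc2ccccc2)ccc1OCc1ccccc1 | intermediate
4 | 3,6-bis(benzyloxy)-2-methoxybenzoic acid | OC(=O)c1c(OC)c(OCc2ccccc2)ccc1OCc1ccccc1 | intermediate
5 | 1-(2,4,6-trihydroxyphenyl)ethan-1-one | CC(=O)c1c(O)cc(O)cc1O | starting material
6 | 2-acetyl-4,6-bis(diazo)-3-hydroxycyclohex-2-ene-1,5-dione | CC(=O)C1=C(O)C(=[N+]=[N-])C(=O)C(=[N+]=[N-])C1=O | intermediate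
7 | 1-(2,4,6-trihydroxy-3,5-dimethoxyphenyl)ethan-1-one | CC(=O)c1c(O)c(OC)c(O)c(OC)c1O | intermediate
8 | 3,6-bis(benzyloxy)-2-methoxybenzoyl chloride | ClC(=O)c1c(OC)c(OCc2ccccc2)ccc1OCc1ccccc1 | intermediate
9 | 1-[3,6-bis(benzyloxy)-2-methoxyphenyl]-3-(2,4,6-trihydroxy-3,5-dimethoxyphenyl)propane-1,3-dione | O=C(CC(=O)c1c(O)c(OC)c(O)c(OC)c1O)c1c(OC)c(OCc2ccccc2)ccc1OCc1ccccc1 | intermediate
10 | 2-[3,6-bis(benzyloxy)-2-methoxyphenyl]-5,7-dihydroxy-6,8-dimethoxy-4H-chromen-4-one | COc1c(OCc2ccccc2)ccc(OCc2ccccc2)c1-c1cc(=O)c2c(O)c(OC)c(O)c(OC)c2o1 | intermediate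
11 | 5,7-dihydroxy-2-(3,6-dihydroxy-2-methoxyphenyl)-6,8-dimethoxy-4H-chromen-4-one | COc1c(O)ccc(O)c1-c1cc(=O)c2c(O)c(OC)c(O)c(OC)c2o1 | target

**Step count**
Total steps: 5. Longest linear sequence: 4 steps (steps 1, 2, 4, 5, from 1 to 11); the ring A branch (step 3, 5 to 7) joins at step 4.

**Steps most likely to fail**

- **Step 3 (the proposed new step).** The second diazo transfer may stall once the first diazo group has withdrawn electron density. Compound 6 may azo-couple with unreacted phenolate. Rhodium-mediated loss of N2 may end in reduction or Wolff-type ring contraction instead of O–H insertion. Compound 6 is also energetic and must stay in dilute solution. The fallback uses known chemistry; it sets out from 5 and comes back at 7. Electrophilic dibromination of 5 (N-bromosuccinimide, 2.05 equiv, MeCN, 0 °C) gives 1-(3,5-dibromo-2,4,6-trihydroxyphenyl)ethan-1-one F1. Copper-mediated methanolysis of both C–Br bonds (NaOMe, CuBr, DMF/MeOH, 110 °C, argon) then gives 7, in the way bromophenols such as 5-bromovanillin are converted into methoxyphenols.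

- **Step 4.** The hindered aroyl chloride may acylate a phenoxide oxygen instead of the enolate carbon, or the polyanion may be too insoluble or too hindered to react cleanly. The fallback replaces the intermolecular C-acylation by an intramolecular acyl transfer; it sets out from 7 (with 8 made from 4 as before) and comes back at 11. Benzylation of 7 (BnBr, 2.1 equiv, K2CO3, acetone, reflux) leaves one chelated hydroxyl and gives 1-[4,6-bis(benzyloxy)-2-hydroxy-3,5-dimethoxyphenyl]ethan-1-one F2. O-Acylation with 8 (pyridine, DMAP) gives 2-acetyl-3,5-bis(benzyloxy)-4,6-dimethoxyphenyl 3,6-bis(benzyloxy)-2-methoxybenzoate F3. Baker–Venkataraman rearrangement (KOH, pyridine, 50 °C) gives 1-[4,6-bis(benzyloxy)-2-hydroxy-3,5-dimethoxyphenyl]-3-[3,6-bis(benzyloxy)-2-methoxyphenyl]propane-1,3-dione F4. Cyclodehydration (AcOH, NaOAc, 110 °C) gives 5,7-bis(benzyloxy)-2-[3,6-bis(benzyloxy)-2-methoxyphenyl]-6,8-dimethoxy-4H-chromen-4-one F5. Hydrogenolysis of all four benzyl ethers (H2, Pd/C) gives 11.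

- **Step 2.** n-BuLi may deprotonate a benzylic CH2 (followed by 1,2-Wittig rearrangement) in competition with the ring C3–H. The fallback does the metalation on a substrate without benzylic protons and brings in the benzyl groups afterwards; it sets out from 1 and comes back at 4. Protection of 1 (MOMCl, i-Pr2NEt, CH2Cl2) gives 2-methoxy-1,4-bis(methoxymethoxy)benzene F6. Lithiation and formylation (n-BuLi, THF, 0 °C; DMF) give 2-methoxy-3,6-bis(methoxymethoxy)benzaldehyde F7. Acetal cleavage (HCl, MeOH, 50 °C) gives 3,6-dihydroxy-2-methoxybenzaldehyde F8. Benzylation (BnBr, K2CO3, DMF) gives 3,6-bis(benzyloxy)-2-methoxybenzaldehyde F9. Pinnick oxidation (NaClO2, NaH2PO4, 2-methyl-2-butene, t-BuOH/H2O) gives 4.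

**Further compounds**
F1 | step 3 | 1-(3,5-dibromo-2,4,6-trihydroxyphenyl)ethan-1-one | CC(=O)c1c(O)c(Br)c(O)c(Br)c1O
F2 | step 4 | 1-[4,6-bis(benzyloxy)-2-hydroxy-3,5-dimethoxyphenyl]ethan-1-one | CC(=O)c1c(O)c(OC)c(OCc2ccccc2)c(OC)c1OCc1ccccc1
F3 | step 4 | 2-acetyl-3,5-bis(benzyloxy)-4,6-dimethoxyphenyl 3,6-bis(benzyloxy)-2-methoxybenzoate | CC(=O)c1c(OC(=O)c2c(OC)c(OCc3ccccc3)ccc2OCc2ccccc2)c(OC)c(OCc2ccccc2)c(OC)c1OCc1ccccc1
F4 | step 4 | 1-[4,6-bis(benzyloxy)-2-hydroxy-3,5-dimethoxyphenyl]-3-[3,6-bis(benzyloxy)-2-methoxyphenyl]propane-1,3-dione | O=C(CC(=O)c1c(O)c(OC)c(OCc2ccccc2)c(OC)c1OCc1ccccc1)c1c(OC)c(OCc2ccccc2)ccc1OCc1ccccc1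
F5 | step 4 | 5,7-bis(benzyloxy)-2-[3,6-bis(benzyloxy)-2-methoxyphenyl]-6,8-dimethoxy-4H-chromen-4-one | COc1c(OCc2ccccc2)ccc(OCc2ccccc2)c1-c1cc(=O)c2c(OCc3ccccc3)c(OC)c(OCc3ccccc3)c(OC)c2o1
F6 | step 2 | 2-methoxy-1,4-bis(methoxymethoxy)benzene | COCOc1ccc(OCOC)c(OC)c1
F7 | step 2 | 2-methoxy-3,6-bis(methoxymethoxy)benzaldehyde | COCOc1ccc(OCOC)c(OC)c1C=O
F8 | step 2 | 3,6-dihydroxy-2-methoxybenzaldehyde | COc1c(O)ccc(O)c1C=O
F9 | step 2 | 3,6-bis(benzyloxy)-2-methoxybenzaldehyde | COc1c(OCc2ccccc2)ccc(OCc2ccccc2)c1C=O
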